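**Strategy.** Everything rests on the C1–C14 bond (cembrane numbering, given below), the bond between the lactone β-carbon and the acetoxy-bearing carbon, instead of the usual C1–C2 bond. C1 is the γ-carbon of a 3-(bromomethyl)butenolide whose C2 substituent shields one face. One intramolecular Nozaki–Hiyama allylation lets that butenolide add through C1 to a C14 aldehyde: it closes the 14-membered ring, sets C1 and C14, and moves the ring double bond into the exocyclic C15=C17 methylene. The precursor is a linear chain carrying the preformed (2S)-butenolide, the 3,4-epoxide, the C5 acetate, the C9 silyl ether, both E-olefins and a terminal β,γ-unsaturated C14 aldehyde.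

Key step: step 19

Numbering used for all chain intermediates: C1 lactone β-CH, C2 lactone O–CH, C3/C4 epoxide (C4 bears Me), C5 (OAc), C6, C7=C8 (C8 bears Me), C9 (OH), C10, C11=C12 (C12 bears Me), C13, C14 (OAc), C15 (=C17H2), C16 lactone C=O. The target is (1R,2S,3S,4S,5R,9S,14R,7E,11E).

Remark on the chemistry: in steps 1, 6 and 10 the antipode of the chiral ligand or catalyst is defined by the configuration or aldehyde face it has to deliver; the ring closure in step 19 is assumed to follow the closed chair transition state (anti, 14S).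

**Step 1**
Reactants: 1 rac-2-vinyloxirane (butadiene monoxide)
Product: 2 (2S)-2-[(4-methoxybenzyl)oxy]but-3-en-1-ol
Conditions: Pd2(dba)3·CHCl3 (1 mol %), DACH-phenyl Trost ligand (3 mol %, antipode giving the 2S ether), Et3B (1 mol %), CH2Cl2, rt
Reagents that add atoms: 4-methoxybenzyl alcohol, COc1ccc(CO)cc1
Why: Pd-catalysed dynamic kinetic asymmetric allylic etherification of the racemic vinyl epoxide, in which both enantiomers pass through equilibrating π-allyl-Pd complexes, boron-tethered delivery of the alcohol gives the branched ether, and the ligand sets C2 (S).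

**Step 2**
Reactants: 2 (2S)-2-[(4-methoxybenzyl)oxy]but-3-en-1-ol; 3 ethyl 2-(triphenyl-λ5-phosphanylidene)propanoate
Product: 5 ethyl (2E,4S)-4-[(4-methoxybenzyl)oxy]-2-methylhexa-2,5-dienoate, via aldehyde 4 (not isolated)
Conditions: Dess–Martin periodinane, CH2Cl2, 0 °C; then 3 added to the same flask, 0 °C → rt
Reagents that add atoms: none
Why: Dess–Martin oxidation with in situ Wittig olefination traps the racemisation-prone α-alkoxy-β,γ-unsaturated aldehyde, and the stabilised α-methyl ylide should give the (E)-trisubstituted enoate (C3=C4) without touching C2.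

**Step 3**
Reactants: 5 ethyl (2E,4S)-4-[(4-methoxybenzyl)oxy]-2-methylhexa-2,5-dienoate
Product: 6 (2E,4S)-4-[(4-methoxybenzyl)oxy]-2-methylhexa-2,5-dien-1-ol
Conditions: DIBAL-H (2.2 equiv), CH2Cl2, −78 °C; Rochelle salt
Reagents that add atoms: none
Why: DIBAL-H 1,2-reduction of the enoate gives the primary allylic alcohol (C5) needed to direct the epoxidation.

**Step 4**
Reactants: 6 (2E,4S)-4-[(4-methoxybenzyl)oxy]-2-methylhexa-2,5-dien-1-ol
Product: 7 [(2S,3S)-3-{(1S)-1-[(4-methoxybenzyl)oxy]prop-2-en-1-yl}-2-methyloxiran-2-yl]methanol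
Conditions: Ti(OiPr)4 (10 mol %), L-(+)-diisopropyl tartrate (12 mol %), t-BuOOH, 4 Å MS, CH2Cl2, −20 °C
Reagents that add atoms: tert-butyl hydroperoxide, CC(C)(C)OO
Why: Sharpless asymmetric epoxidation of the (E)-2-methyl primary allylic alcohol, in which reagent control by L-(+)-tartrate sets 3S,4S (the sense established for E-allylic alcohols) and the undirected vinyl group is left alone.

**Step 5**
Reactants: 7 [(2S,3S)-3-{(1S)-1-[(4-methoxybenzyl)oxy]prop-2-en-1-yl}-2-methyloxiran-2-yl]methanol
Product: 8 (2R,3S)-3-{(1S)-1-[(4-methoxybenzyl)oxy]prop-2-en-1-yl}-2-methyloxirane-2-carbaldehyde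
Conditions: Dess–Martin periodinane, pyridine, CH2Cl2, 0 °C → rt
Reagents that add atoms: none
Why: Dess–Martin oxidation gives the α-quaternary epoxy aldehyde, which has no α-hydrogen and cannot epimerise (the descriptor at C4 changes only by CIP priority).

**Step 6**
Reactants: 8 (2R,3S)-3-{(1S)-1-[(4-methoxybenzyl)oxy]prop-2-en-1-yl}-2-methyloxirane-2-carbaldehyde; 9 4,4,5,5-tetramethyl-2-(propa-1,2-dien-1-yl)-1,3,2-dioxaborolane
Product: 10 (1R)-1-[(2S,3S)-3-{(1S)-1-[(4-methoxybenzyl)oxy]prop-2-en-1-yl}-2-methyloxiran-2-yl]but-3-yn-1-ol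
Conditions: 9 (1.5 equiv), TRIP chiral phosphoric acid (10 mol %, antipode for Re-face attack), 4 Å MS, toluene, −20 °C
Reagents that add atoms: none
Why: Chiral phosphoric acid-catalysed asymmetric propargylation (allenylboration through a six-membered SE2′ transition state), in which the catalyst directs the propargyl group to the Re face of the aldehyde and so sets 5R over the weak bias of the α-quaternary epoxide.

**Step 7**
Reactants: 10 (1R)-1-[(2S,3S)-3-{(1S)-1-[(4-methoxybenzyl)oxy]prop-2-en-1-yl}-2-methyloxiran-2-yl]but-3-yn-1-ol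
Product: 11 (1R)-1-[(2S,3S)-3-{(1S)-1-[(4-methoxybenzyl)oxy]prop-2-en-1-yl}-2-methyloxiran-2-yl]but-3-yn-1-yl acetate
Conditions: Ac2O, pyridine, DMAP (cat.), CH2Cl2, 0 °C → rt
Reagents that add atoms: acetic anhydride, CC(=O)OC(C)=O
Why: Standard acetylation installs the C5 acetate of the target, so this oxygen needs no protecting group.

**Step 8**
Reactants: 12 tert-butyl(but-3-yn-1-yloxy)dimethylsilane
Product: 15 (3E)-6-[(tert-butyldimethylsilyl)oxy]-4-methylhex-3-en-1-ol, via alkenyldimethylalane 13 (not isolated), via lithium alkenylalanate 14 (not isolated)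
Conditions: Me3Al (2.5 equiv), Cp2ZrCl2 (0.25 equiv), CH2Cl2, 0 °C → rt; then THF, n-BuLi, −78 °C; then ethylene oxide, −78 °C → rt; aq. Rochelle salt
Reagents that add atoms: trimethylaluminium, C[Al](C)C; ethylene oxide, C1CO1
Why: Negishi Zr-catalysed syn-carboalumination places methyl at C12 and aluminium at C11 (11E by cis addition), and the derived alanate opens ethylene oxide with retention of the alkene geometry to add C10 and C9.

**Step 9**
Reactants: 15 (3E)-6-[(tert-butyldimethylsilyl)oxy]-4-methylhex-3-en-1-ol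
Product: 16 (3E)-6-[(tert-butyldimethylsilyl)oxy]-4-methylhex-3-enal
Conditions: Dess–Martin periodinane, pyridine, CH2Cl2, 0 °C; used crude
Reagents that add atoms: none
Why: Buffered Dess–Martin oxidation should give the β,γ-unsaturated aldehyde without migration of the double bond into conjugation.

**Step 10**
Reactants: 11 (1R)-1-[(2S,3S)-3-{(1S)-1-[(4-methoxybenzyl)oxy]prop-2-en-1-yl}-2-methyloxiran-2-yl]but-3-yn-1-yl acetate; 16 (3E)-6-[(tert-butyldimethylsilyl)oxy]-4-methylhex-3-enal
Product: 17 C1–C14 chain propargylic alcohol (2S,3S,4S,5R,9S,11E): C1 as vinyl CH=CH2, 2-OPMB, 3,4-epoxide (4-Me), 5-OAc, C7≡C8, 9-OH, 12-Me, 14-OTBS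
Conditions: Me2Zn, ProPhenol ligand (20 mol %, antipode for Re-face addition), Ph3P=O (40 mol %), toluene, 0 °C; slow addition of 16
Reagents that add atoms: none
Why: Zn-ProPhenol-catalysed asymmetric alkynylation, in which the alkynylzinc formed from 11 and Me2Zn adds to the Re face of the aldehyde within the dinuclear zinc catalyst to set 9S, while acetate, epoxide and ethers tolerate the organozinc.

**Step 11**
Reactants: 17 C1–C14 chain propargylic alcohol
Product: 18 (7Z)-8-(tributylstannyl) alkenol: as 17 but C7H=C8(SnBu3), H-7 trans to tin, C6 and C9 trans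
Conditions: Bu3SnH, [Cp*RuCl]4 (2.5 mol %), CH2Cl2, rt
Reagents that add atoms: tributyltin hydride, CCCC[SnH](CCCC)CCCC
Why: Ru-catalysed hydroxyl-directed trans-hydrostannation, in which the free C9–OH steers tin to the proximal alkyne carbon C8 and hydrogen adds trans at C7, fixing C6 and C9 trans.

**Step 12**
Reactants: 18 (7Z)-8-(tributylstannyl) alkenol
Product: 19 (7E,11E)-dienol: as 17 but C7H=C8(Me), 9S-OH free
Conditions: MeI, CuTC, [NBu4][Ph2PO2], Pd(PPh3)4 (5 mol %), DMF, rt
Reagents that add atoms: iodomethane, CI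
Why: Stille-type C-methylation of the α-hydroxy alkenylstannane (Pd/Cu with a phosphinate tin scavenger) proceeds with retention of geometry and gives the (7E)-trisubstituted olefin carrying the C8 methyl.

**Step 13**
Reactants: 19 (7E,11E)-dienol
Product: 20 9,14-bis-O-TBS ether of 19
Conditions: TBSCl, imidazole, DMF, rt
Reagents that add atoms: tert-butyldimethylsilyl chloride, CC(C)(C)[Si](C)(C)Cl
Why: Silylation of the secondary allylic alcohol under neutral imidazole conditions spares the epoxide and the acetate.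

**Step 14**
Reactants: 20 9,14-bis-O-TBS ether
Product: 21 C2 alcohol: 20 with the PMB ether replaced by OH
Conditions: DDQ, CH2Cl2/pH 7 buffer, 0 °C
Reagents that add atoms: none
Why: Oxidative PMB cleavage with DDQ (benzylic hydride abstraction, then hydrolysis) frees only the C2 hydroxyl, since silyl ethers, acetate and epoxide are inert.

**Step 15**
Reactants: 21 C2 alcohol; 22 2-(bromomethyl)prop-2-enoic acid
Product: 23 2-(bromomethyl)acrylate ester of 21 at O-2
Conditions: DIC, DMAP (5 mol %), CH2Cl2, −20 → 0 °C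
Reagents that add atoms: none
Why: Steglich-type carbodiimide esterification at low temperature with only catalytic DMAP limits SN2′ attack on the allylic bromide.

**Step 16**
Reactants: 23 2-(bromomethyl)acrylate ester
Product: 24 (2S)-butenolide: 3-(bromomethyl)furan-2(5H)-one carrying the C3–C14 chain at its C5 (= C2)
Conditions: Grubbs II (10 mol %), toluene (5 mM), 70 °C, Ar sparge
Reagents that add atoms: none
Why: Ring-closing metathesis of the terminal vinyl group onto the 1,1-disubstituted acrylate closes the five-membered butenolide (C15=C1) with loss of ethylene, five-ring closure being faster than reaction at the trisubstituted olefins.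

**Step 17**
Reactants: 24 (2S)-butenolide bromide
Product: 25 C14 primary alcohol (9-OTBS retained)
Conditions: HF·pyridine, pyridine, THF, 0 °C
Reagents that add atoms: none
Why: Buffered HF·pyridine desilylation cleaves the unhindered primary silyl ether much faster than the secondary allylic one.

**Step 18**
Reactants: 25 C14 primary alcohol
Product: 26 C14 aldehyde (seco-aldehyde)
Conditions: Dess–Martin periodinane, pyridine, CH2Cl2, 0 °C; used at once
Reagents that add atoms: none
Why: Buffered Dess–Martin oxidation gives the β,γ-unsaturated C14 aldehyde, which is used immediately to avoid conjugation.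

**Step 19**
Reactants: 26 C14 aldehyde (seco-aldehyde)
Product: 28 (14S)-macrocyclic alcohol (14-epi-14-O-deacetyl-9-O-TBS-michaolide A), via allylchromium species 27 (not isolated)
Conditions: CrCl2 (10 equiv), 4 Å MS, THF, rt; 26 added by syringe pump over 12 h (final 1 mM); aq. NH4Cl at 0 °C
Reagents that add atoms: none
Why: CrCl2 reduces the allylic C17–Br bond to an allylchromium(III) species, which adds through its γ-carbon C1 to the tethered C14 aldehyde (SE2′, six-membered Zimmerman–Traxler transition state), so that the C15=C1 ring olefin becomes the exocyclic C15=C17 methylene; this is a Nozaki–Hiyama carbonyl allylation, and its closest precedents are the Cr- or Zn-mediated allylations of aldehydes with 3-(bromomethyl)furan-2(5H)-one and the Cr-mediated macrocyclic allylations used for cembranoids. The 14-membered carbocycle is closed in the 14-exo-trig mode at the aldehyde carbonyl, with formation of the C1–C14 bond. C1 (R) is controlled by the C2 stereocentre of the planar butenolide, whose epoxide-bearing substituent forces C–C bond formation on the opposite face (trans-lactone); C14 is controlled by the chair transition state, in which the ring-locked E-type allyl geometry and an equatorial C13 chain should give the anti (14S) carbinol. The step needs γ- over α-attack, which the SE2′ course of allylchromium and the smaller (14 versus 16) ring secure, and intra- over intermolecular reaction, which slow addition at high dilution secures. It also needs the lactone C2–O bond to survive, which is expected because that bond lies in the nodal plane of the allyl π system and is poorly aligned for 1,4-elimination. Epoxide, acetate and silyl ether are inert to Cr(II) and Cr(III) under these neutral conditions.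

**Step 20**
Reactants: 28 (14S)-macrocyclic alcohol
Product: 29 9-O-TBS-michaolide A (14R acetate)
Conditions: PPh3, DIAD, AcOH, toluene, 0 °C → rt
Reagents that add atoms: acetic acid, CC(=O)O
Why: Mitsunobu esterification with acetic acid, in which SN2 displacement of the C14 oxyphosphonium inverts 14S to the required 14R and installs the acetate in the same operation under non-basic conditions that avoid translactonisation.

**Step 21**
Reactants: 29 9-O-TBS-michaolide A
Product: 30 michaolide A
Conditions: HF·pyridine, pyridine, THF, 0 °C → rt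
Reagents that add atoms: none
Why: Buffered fluoride desilylation removes the remaining secondary silyl ether, while acetates, epoxide and the α-methylene lactone are stable to HF·pyridine.

**Compound list**

1 | rac-2-vinyloxirane | C=CC1CO1 | starting material
2 | (2S)-2-[(4-methoxybenzyl)oxy]but-3-en-1-ol | C=C[C@@H](CO)OCc1ccc(OC)cc1 | intermediate
3 | ethyl 2-(triphenyl-λ5-phosphanylidene)propanoate | CCOC(=O)C(C)=P(c1ccccc1)(c1ccccc1)c1ccccc1 | starting material
4 | (2S)-2-[(4-methoxybenzyl)oxy]but-3-enal | C=C[C@@H](C=O)OCc1ccc(OC)cc1 | intermediate (not isolated)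
5 | ethyl (2E,4S)-4-[(4-methoxybenzyl)oxy]-2-methylhexa-2,5-dienoate | CCOC(=O)/C(C)=C/[C@H](C=C)OCc1ccc(OC)cc1 | intermediate
6 | (2E,4S)-4-[(4-methoxybenzyl)oxy]-2-methylhexa-2,5-dien-1-ol | OC/C(C)=C/[C@H](C=C)OCc1ccc(OC)cc1 | intermediate
7 | [(2S,3S)-3-{(1S)-1-[(4-methoxybenzyl)oxy]prop-2-en-1-yl}-2-methyloxiran-2-yl]methanol | OC[C@]1(C)O[C@H]1[C@H](C=C)OCc1ccc(OC)cc1 | intermediate
8 | (2R,3S)-3-{(1S)-1-[(4-methoxybenzyl)oxy]prop-2-en-1-yl}-2-methyloxirane-2-carbaldehyde | O=C[C@]1(C)O[C@H]1[C@H](C=C)OCc1ccc(OC)cc1 | intermediate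
9 | 4,4,5,5-tetramethyl-2-(propa-1,2-dien-1-yl)-1,3,2-dioxaborolane | C=C=CB1OC(C)(C)C(C)(C)O1 | starting material
10 | (1R)-1-[(2S,3S)-3-{(1S)-1-[(4-methoxybenzyl)oxy]prop-2-en-1-yl}-2-methyloxiran-2-yl]but-3-yn-1-ol | C#CC[C@@H](O)[C@]1(C)O[C@H]1[C@H](C=C)OCc1ccc(OC)cc1 | intermediate
11 | (1R)-1-[(2S,3S)-3-{(1S)-1-[(4-methoxybenzyl)oxy]prop-2-en-1-yl}-2-methyloxiran-2-yl]but-3-yn-1-yl acetate | C#CC[C@@H](OC(C)=O)[C@]1(C)O[C@H]1[C@H](C=C)OCc1ccc(OC)cc1 | intermediate
12 | tert-butyl(but-3-yn-1-yloxy)dimethylsilane | C#CCCO[Si](C)(C)C(C)(C)C | starting material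
13 | [(1E)-4-{[tert-butyl(dimethyl)silyl]oxy}-2-methylbut-1-en-1-yl]dimethylalumane | C[Al](C)/C=C(\C)CCO[Si](C)(C)C(C)(C)C | intermediate (not isolated)
14 | lithium butyl[(1E)-4-{[tert-butyl(dimethyl)silyl]oxy}-2-methylbut-1-en-1-yl]dimethylalanate | [Li+].CCCC[Al-](C)(C)/C=C(\C)CCO[Si](C)(C)C(C)(C)C | intermediate (not isolated)
15 | (3E)-6-[(tert-butyldimethylsilyl)oxy]-4-methylhex-3-en-1-ol | OCC/C=C(\C)CCO[Si](C)(C)C(C)(C)C | intermediate
16 | (3E)-6-[(tert-butyldimethylsilyl)oxy]-4-methylhex-3-enal | O=CC/C=C(\C)CCO[Si](C)(C)C(C)(C)C | intermediate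
17 | C1–C14 chain propargylic alcohol (2S,3S,4S,5R,9S,11E; C1 vinyl, 2-OPMB, 3,4-epoxide, 5-OAc, 7-yne, 9-OH, 14-OTBS) | CC(C)(C)[Si](C)(C)OCC/C(C)=C/C[C@H](O)C#CC[C@@H](OC(C)=O)[C@]1(C)O[C@H]1[C@H](C=C)OCc1ccc(OC)cc1 | intermediate
18 | (7Z)-8-(tributylstannyl) alkenol derived from 17 | CC(C)(C)[Si](C)(C)OCC/C(C)=C/C[C@H](O)/C(=C/C[C@@H](OC(C)=O)[C@]1(C)O[C@H]1[C@H](C=C)OCc1ccc(OC)cc1)[Sn](CCCC)(CCCC)CCCC | intermediate
19 | (7E,11E)-dienol (8-Me, 9S-OH) | CC(C)(C)[Si](C)(C)OCC/C(C)=C/C[C@H](O)/C(C)=C/C[C@@H](OC(C)=O)[C@]1(C)O[C@H]1[C@H](C=C)OCc1ccc(OC)cc1 | intermediate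
20 | 9,14-bis-O-TBS ether of 19 | CC(C)(C)[Si](C)(C)OCC/C(C)=C/C[C@H](O[Si](C)(C)C(C)(C)C)/C(C)=C/C[C@@H](OC(C)=O)[C@]1(C)O[C@H]1[C@H](C=C)OCc1ccc(OC)cc1 | intermediate
21 | C2 alcohol (PMB removed) | CC(C)(C)[Si](C)(C)OCC/C(C)=C/C[C@H](O[Si](C)(C)C(C)(C)C)/C(C)=C/C[C@@H](OC(C)=O)[C@]1(C)O[C@H]1[C@H](C=C)O | intermediate
22 | 2-(bromomethyl)prop-2-enoic acid | C=C(CBr)C(=O)O | starting material
23 | 2-(bromomethyl)acrylate ester of 21 | CC(C)(C)[Si](C)(C)OCC/C(C)=C/C[C@H](O[Si](C)(C)C(C)(C)C)/C(C)=C/C[C@@H](OC(C)=O)[C@]1(C)O[C@H]1[C@H](C=C)OC(=O)C(=C)CBr | intermediate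
24 | (2S)-3-(bromomethyl)butenolide with C3–C14 chain, 14-OTBS | CC(C)(C)[Si](C)(C)OCC/C(C)=C/C[C@H](O[Si](C)(C)C(C)(C)C)/C(C)=C/C[C@@H](OC(C)=O)[C@]1(C)O[C@H]1[C@H]1OC(=O)C(CBr)=C1 | intermediate
25 | C14 primary alcohol | OCC/C(C)=C/C[C@H](O[Si](C)(C)C(C)(C)C)/C(C)=C/C[C@@H](OC(C)=O)[C@]1(C)O[C@H]1[C@H]1OC(=O)C(CBr)=C1 | intermediate
26 | C14 aldehyde (seco-aldehyde) | O=CC/C(C)=C/C[C@H](O[Si](C)(C)C(C)(C)C)/C(C)=C/C[C@@H](OC(C)=O)[C@]1(C)O[C@H]1[C@H]1OC(=O)C(CBr)=C1 | intermediate
27 | allylchromium(III) species (Cl2Cr at C17) | O=CC/C(C)=C/C[C@H](O[Si](C)(C)C(C)(C)C)/C(C)=C/C[C@@H](OC(C)=O)[C@]1(C)O[C@H]1[C@H]1OC(=O)C(C[Cr](Cl)Cl)=C1 | intermediate (not isolated)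
28 | (14S)-macrocyclic alcohol (14-epi-14-O-deacetyl-9-O-TBS-michaolide A) | C=C1C(=O)O[C@H]2[C@H]1[C@@H](O)C/C(C)=C/C[C@H](O[Si](C)(C)C(C)(C)C)/C(C)=C/C[C@@H](OC(C)=O)[C@]1(C)O[C@@H]21 | intermediate
29 | 9-O-TBS-michaolide A | C=C1C(=O)O[C@H]2[C@H]1[C@H](OC(C)=O)C/C(C)=C/C[C@H](O[Si](C)(C)C(C)(C)C)/C(C)=C/C[C@@H](OC(C)=O)[C@]1(C)O[C@@H]21 | intermediate
30 | michaolide A | C=C1C(=O)O[C@H]2[C@H]1[C@H](OC(C)=O)C/C(C)=C/C[C@H](O)/C(C)=C/C[C@@H](OC(C)=O)[C@]1(C)O[C@@H]21 | target

**Summary**

Total step count: 21. Longest linear sequence: 19 steps (steps 1–7, then 10–21); the C9–C14 aldehyde branch (steps 8–9) joins at step 10.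

Steps most likely to fail:

Step 19. The ring closure may show poor or reversed facial selectivity at the aldehyde carbon, because the tether can force the C13 chain axial in the chair transition state; oligomerisation is limited by dilution. Fallback: the route then uses retention instead of inversion at C14. It sets out from 26 under the same ring closure; the syn product, the (14R)-macrocyclic alcohol F1, is acetylated directly (Ac2O, pyridine, DMAP, CH2Cl2, 0 °C) and comes back to the route at 29, so that either C14 epimer is carried forward.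

Step 16. Ring closure at the electron-poor, 1,1-disubstituted bromomethylacrylate may be slow, with loss of the allylic bromide or catalyst decay competing. Fallback: the bromide is introduced only after the metathesis. It sets out from 21. Commercial 2-(hydroxymethyl)prop-2-enoic acid is silylated twice (Et3SiCl, imidazole, DMF) to the silyl ester triethylsilyl 2-{[(triethylsilyl)oxy]methyl}prop-2-enoate F2, which is not isolated; its silyl ester is hydrolysed on work-up (K2CO3, aq. MeOH, 0 °C) to 2-{[(triethylsilyl)oxy]methyl}prop-2-enoic acid F3. Esterification of 21 with F3 (DIC, DMAP) should give the silyloxymethyl acrylate F4. Ring-closing metathesis (Grubbs II, toluene, 70 °C) should give the 3-(triethylsilyloxymethyl)butenolide F5. Brief HF·pyridine/pyridine at −20 °C should give the 3-(hydroxymethyl)butenolide F6, and an Appel bromination (CBr4, PPh3, CH2Cl2, −20 °C) comes back to the route at 24.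

Step 20. The activated C14 oxyphosphonium may undergo E2 elimination toward C13 (conjugated diene), or displacement at the β-branched carbinol may not occur. Fallback: activation and displacement are separated. It sets out from 28: chloromethanesulfonyl chloride and pyridine (CH2Cl2, 0 °C) should give the C14 chloromethanesulfonate F7, which is displaced with inversion by caesium acetate and 18-crown-6 (toluene, 60 °C) and comes back to the route at 29.

**Further compounds**

F1 | step 19 | (14R)-macrocyclic alcohol (14-O-deacetyl-9-O-TBS-michaolide A) | C=C1C(=O)O[C@H]2[C@H]1[C@H](O)C/C(C)=C/C[C@H](O[Si](C)(C)C(C)(C)C)/C(C)=C/C[C@@H](OC(C)=O)[C@]1(C)O[C@@H]21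
F2 | step 16 | triethylsilyl 2-{[(triethylsilyl)oxy]methyl}prop-2-enoate | C=C(CO[Si](CC)(CC)CC)C(=O)O[Si](CC)(CC)CC
F3 | step 16 | 2-{[(triethylsilyl)oxy]methyl}prop-2-enoic acid | C=C(CO[Si](CC)(CC)CC)C(=O)O
F4 | step 16 | 2-(triethylsilyloxymethyl)acrylate ester of 21 | CC(C)(C)[Si](C)(C)OCC/C(C)=C/C[C@H](O[Si](C)(C)C(C)(C)C)/C(C)=C/C[C@@H](OC(C)=O)[C@]1(C)O[C@H]1[C@H](C=C)OC(=O)C(=C)CO[Si](CC)(CC)CC
F5 | step 16 | (2S)-3-(triethylsilyloxymethyl)butenolide with C3–C14 chain | CC(C)(C)[Si](C)(C)OCC/C(C)=C/C[C@H](O[Si](C)(C)C(C)(C)C)/C(C)=C/C[C@@H](OC(C)=O)[C@]1(C)O[C@H]1[C@H]1OC(=O)C(CO[Si](CC)(CC)CC)=C1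
F6 | step 16 | (2S)-3-(hydroxymethyl)butenolide with C3–C14 chain | CC(C)(C)[Si](C)(C)OCC/C(C)=C/C[C@H](O[Si](C)(C)C(C)(C)C)/C(C)=C/C[C@@H](OC(C)=O)[C@]1(C)O[C@H]1[C@H]1OC(=O)C(CO)=C1
F7 | step 20 | C14 chloromethanesulfonate of 28 | C=C1C(=O)O[C@H]2[C@H]1[C@@H](OS(=O)(=O)CCl)C/C(C)=C/C[C@H](O[Si](C)(C)C(C)(C)C)/C(C)=C/C[C@@H](OC(C)=O)[C@]1(C)O[C@@H]21
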